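All runs were computed with constants of no real substance; noise was put on by code.

One equivalent here is one starting complex charged, so we count every amount as a fraction of that charge.

| flask | starting complex | incoming ligand | protic impurity | remark | time |
|---|---|---|---|---|---|
| alder | 0.50 M | 0.90 equiv | 0.63 M | run made earlier |  |
| birch | 0.50 M | 0.90 equiv | 0.64 M | run made earlier |  |
| maple | 0.50 M | 0.90 equiv | 0.66 M | run made earlier |  |
| east | 0.50 M | 0.900 equiv | 0.500 M |  | 25 min |
| north | 0.50 M | 0.900 equiv | 0.750 M |  | 25 min |

| run | time / min | over-reaction product / % | complex with one exchanged / % | complex with two exchanged / % | starting complex / % |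
|---|---|---|---|---|---|
| alder | 1.33 | 7.3 | 34.1 | 6.1 | 55.0 |
| alder | 2.50 | 12.4 | 29.7 | 0.4 | 53.9 |
| alder | 5.00 | 15.9 | 22.5 | 0.6 | 62.7 |
| alder | 10.0 | 19.2 | 12.8 | 0 | 68.9 |
| alder | 20.0 | 18.0 | 7.0 | 0 | 74.2 |
| birch | 1.50 | 7.0 | 33.1 | 5.0 | 53.2 |
| birch | 4.00 | 13.9 | 22.2 | 3.2 | 59.6 |
| birch | 8.00 | 19.1 | 17.9 | 0 | 66.1 |
| birch | 12.0 | 18.7 | 10.5 | 0.9 | 70.5 |
| birch | 20.0 | 20.1 | 5.3 | 0.3 | 72.0 |
| maple | 1.50 | 9.8 | 34.1 | 4.9 | 53.7 |
| maple | 4.00 | 15.4 | 25.2 | 2.3 | 59.6 |
| maple | 8.00 | 16.8 | 16.0 | 0.8 | 65.4 |
| maple | 12.0 | 17.9 | 11.2 | 1.1 | 69.7 |
| maple | 20.0 | 18.7 | 5.4 | 1.1 | 74.1 |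

(standard deviation of a reading: 1 percentage point)



- which of these there is most of at the end, counted by the starting complex in it, east (complex with two exchanged / complex with one exchanged / starting complex / over-reaction product)
- which of these there is most of at the end, counted by the starting complex in it, north (complex with two exchanged / complex with one exchanged / starting complex / over-reaction product)
- amount of the one of these that there is most of at the end, in percent of the starting complex charged, east
- amount of the one of these that there is most of at the end, in percent of the starting complex charged, north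

We follow the incoming ligand through a ligand budget. At 20.0 min the three earlier runs average 18.9 % over-reaction product and 5.90 % complex with one exchanged. We assume that the product, which grows as the complex with two exchanged fades, holds 2 ligands. Of 0.90 charged, the impurity has then taken about 0.462, with free ligand and the complex with two exchanged neglected. Those runs carry 1.29 equivalents of impurity, so we define the quench ratio per equivalent, ligand taken by impurity per ligand locked in product for each equivalent of impurity, as κ = 0.949.

Assuming proportionality, which runs this close together do not test, holding the one-exchanged reading unchanged at the end, and again neglecting the complex with two exchanged: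

ρ = κ × equivalents of impurity

product = (ligand equivalents − one-exchanged) / (2(1 + ρ))

starting complex = 1 − product − one-exchanged

East: ρ = 0.949, product 21.6 %, starting complex 72.5 %.

North: ρ = 1.42, product 17.4 %, starting complex 76.7 %.

The forecast names starting complex for both flasks, at 70 % in east and 80 % in north, figures that differ from ours, and states: “no stoichiometric cliff is expected”.

East ends with 72.4 % of starting complex and 22.4 % of product, north with 77.3 % and 18.2 %.

    starting complex + incoming ligand ⇌ leaving ligand + complex with one exchanged (K = 4.70, k = 0.0900 M⁻¹ s⁻¹)
    complex with one exchanged + incoming ligand ⇌ leaving ligand + complex with two exchanged (K = 1.40, k = 0.110 M⁻¹ s⁻¹)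
    complex with two exchanged + incoming ligand ⇌ leaving ligand + complex with three exchanged (K = 0.170, k = 0.0560 M⁻¹ s⁻¹)
    protic impurity + incoming ligand → quenched reagent (k = 0.0200 M⁻¹ s⁻¹)
    complex with two exchanged → over-reaction product (k = 0.0140 s⁻¹)

In east at 25.0 min the first exchange, taken alone, relaxes with a half-life of 0.303 min, short against 25 min, while the incoming ligand, the limiting reagent, is down to 0.70 % of its charge. Quenched reagent over ligand in product stands there at 0.880, against our ρ of 0.949.

For the neighbour of east with 0.30 M of impurity, κ gives ρ = 0.569, product 26.8 % and starting complex 67.3 %. That flask computes to 27.3 % and 66.7 %.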